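Numbering (longipinane, kept for all intermediates): C1 ketone, C2=C3(CH3), bridgeheads C4 and C11, C5, C6 (CMe2), C7 (O-angeloyl), C8 (O-2-methylbutanoyl), C9 (OH), C10 (quaternary, CH3). Rings: cyclobutane C4–C5–C11–C10, cyclohexenone C1–C2–C3–C4–C5–C11, seven-membered ring C5–C6–C7–C8–C9–C10–C11.
Enabling feature: the only free hydroxyl (C9) sits next to the quaternary cyclobutane carbon C10, so C9–O/C10 is the imprint of an opened epoxide (β-oxy tertiary radical). C10 lies 1,4 to C4 across the C11–C5 bond shared by the six- and seven-membered rings, and with the carbonyl parked at C2, C4 is an enone β-carbon.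
Key disconnection C10–C4: target ⇒ (carbonyl shift C1/C2) tricyclic C2 ketone 25 ⇒ cis-fused 6–7 epoxy enone 22, an isomer of the target that already bears both esters. One reductive radical 4-exo closure makes the cyclobutane, the quaternary centre and the free C9–OH.
22 ⇒ allylic C2–H oxidation, OH-directed epoxidation, ring-closing metathesis (C9=C10) on the native isopropenyl group, syn-alkoxyallylboration (C7–C8), Ireland–Claisen rearrangement (C5–C6) ⇒ (1S,4R)-p-mentha-2,8-dien-1-ol.
Ring order: six-membered ring (bought), seven-membered ring (step 8), cyclobutane (step 12, last).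

Key step: step 12

Remark: 1, 2, 9, 13 and 20 are taken as purchasable. The C3 configuration drawn for 25–29 is the one expected from protonation on the open face and does not matter, because C3 becomes trigonal again in step 16.

Step 1
Reactants: 1 (1S,4R)-p-mentha-2,8-dien-1-ol (OH and isopropenyl on the same ring face); 2 isobutyryl chloride
Product: 3 (1S,4R)-1-methyl-4-(prop-1-en-2-yl)cyclohex-2-en-1-yl isobutyrate
Conditions: Et3N, DMAP (cat.), CH2Cl2, 0 °C to rt
Reagents that add atoms: none
Why: DMAP-catalysed acylation takes place at oxygen only, so the tertiary allylic C3–O bond and both stereocentres of 1 stay untouched.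

Step 2
Reactants: 3 isobutyrate
Product: 6 2-methyl-2-[(1S,6R)-3-methyl-6-(prop-1-en-2-yl)cyclohex-2-en-1-yl]propanoic acid, via silyl ketene acetal 4 (not isolated), via trimethylsilyl ester 5 (not isolated)
Conditions: LiN(iPr)2, THF, −78 °C; Me3SiCl; −78 °C to 60 °C; aq. HCl work-up
Reagents that add atoms: none
Why: Ireland–Claisen rearrangement: ketene acetal 4 (no E/Z issue, two methyl groups on the terminus) shifts suprafacially, so the C5–C6 bond forms on the ring face that held the C3–O bond, which is the isopropenyl face, and this sets C5 cis to C11 while the alkene moves to C3=C4.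

Step 3
Reactants: 6 acid
Product: 7 2-methyl-2-[(1S,6R)-3-methyl-6-(prop-1-en-2-yl)cyclohex-2-en-1-yl]propan-1-ol
Conditions: LiAlH4, Et2O, 0 °C to reflux; aqueous NaOH work-up
Reagents that add atoms: none
Why: Hydride reduction of the carboxylic acid leaves the unactivated alkenes and both stereocentres alone.

Step 4
Reactants: 7 neopentyl alcohol
Product: 8 2-methyl-2-[(1S,6R)-3-methyl-6-(prop-1-en-2-yl)cyclohex-2-en-1-yl]propanal
Conditions: Dess–Martin periodinane, CH2Cl2, rt
Reagents that add atoms: none
Why: Dess–Martin oxidation stops at the aldehyde, which has a quaternary α-carbon and therefore cannot enolise or epimerise.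

Step 5
Reactants: 8 aldehyde; 9 allyl methoxymethyl ether
Product: 12 (3S,4S)-4-(methoxymethoxy)-2-methyl-2-[(1S,6R)-3-methyl-6-(prop-1-en-2-yl)cyclohex-2-en-1-yl]hex-5-en-3-ol, via allylborane 10 (not isolated), via borinate 11 (not isolated)
Conditions: 9, s-BuLi, THF, −78 °C; (+)-Ipc2BOMe; BF3·OEt2; then 8, −78 °C to rt; NaOH, H2O2
Reagents that add atoms: none
Why: Brown (Z)-γ-alkoxyallylboration: the closed chair transition state turns the Z geometry of 10 into the syn (threo) C7/C8 relationship, and the isopinocampheyl groups derived from (−)-α-pinene direct attack to the Re face of the aldehyde (7S,8S), under reagent control because C6 is not stereogenic.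

Step 6
Reactants: 12 alcohol; 13 angelic acid
Product: 15 C7 angelate of 12 (MOM ether kept at O-8), via mixed anhydride 14 (not isolated)
Conditions: 13, 2,4,6-trichlorobenzoyl chloride, Et3N, toluene, rt; then 12, 80 °C
Reagents that add atoms: none
Why: Yamaguchi-type esterification through 14, run without a nucleophilic catalyst, acylates the hindered C7–OH at the less shielded angeloyl carbonyl and keeps the Z alkene from isomerising to the tiglate; no stereocentre is touched.

Step 7
Reactants: 15 angelate MOM ether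
Product: 17 (3S,4S)-4-hydroxy-2-methyl-2-[(1S,6R)-3-methyl-6-(prop-1-en-2-yl)cyclohex-2-en-1-yl]hex-5-en-3-yl angelate, via bromomethyl ether 16 (not isolated)
Conditions: Me2BBr, CH2Cl2, −78 °C; then aq. NaHCO3
Reagents that add atoms: none
Why: Bromoborane cleavage of the acetal, followed by hydrolysis of 16, removes the MOM group at low temperature without acid strong enough to protonate the alkenes or to move the angelate.

Step 8
Reactants: 17 triene
Product: 18 himachala-3,9-dien-8-ol 7-angelate (cis-fused; O-7/O-8 trans; C5 C7 C8 C11 as in the target)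
Conditions: second-generation Hoveyda–Grubbs catalyst (5 mol %), toluene (2 mM), 80 °C
Reagents that add atoms: none
Why: Ring-closing metathesis starts at the vinyl group and closes onto the isopropenyl group; the cis arrangement on the cyclohexene and the gem-dimethyl group at C6 favour the seven-membered ring, while C3=C4 and the angelate are too substituted to take part.

Step 9
Reactants: 18 allylic alcohol
Product: 19 9,10-epoxyhimachal-3-en-8-ol 7-angelate (epoxide oxygen cis to O-8 and on the face opposite to the six-membered ring)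
Conditions: VO(acac)2 (5 mol %), t-BuOOH, CH2Cl2, 0 °C
Reagents that add atoms: tert-butyl hydroperoxide CC(C)(C)OO
Why: Vanadium-catalysed hydroxyl-directed epoxidation delivers oxygen to C9=C10 from the face of the C8–OH, which is also the convex face turned away from the cyclohexene, so C9 and C10 are set syn to O-8 and the undirected C3=C4 alkene is left alone.

Step 10
Reactants: 19 epoxy alcohol; 20 (R)-2-methylbutanoic acid
Product: 21 9,10-epoxyhimachal-3-ene 7-angelate 8-[(R)-2-methylbutanoate]
Conditions: DCC, DMAP (cat.), CH2Cl2, 0 °C to rt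
Reagents that add atoms: none
Why: Steglich esterification acylates the only free hydroxyl under near-neutral conditions that neither open the epoxide nor epimerise the α-centre of 20.

Step 11
Reactants: 21 epoxy diester
Product: 22 9,10-epoxyhimachal-3-en-2-one 7-angelate 8-[(R)-2-methylbutanoate]
Conditions: Rh2(cap)4 (dirhodium tetracaprolactamate, 1 mol %), t-BuOOH (70% aq.), ClCH2CH2Cl, 40 °C
Reagents that add atoms: tert-butyl hydroperoxide CC(C)(C)OO
Why: Radical allylic C–H oxidation: C2 is the only allylic methylene, C5–H is tertiary, shielded by C6 and cannot end as a ketone, and oxygen capture at the C4 end of the allyl radical is blocked by the C5 substituent, as in the known C6 oxidation of 3-substituted p-mentha-1,8-dienes.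

Step 12
Reactants: 22 epoxy enone
Product: 25 9-hydroxylongipinan-2-one 7-angelate 8-[(R)-2-methylbutanoate] (C3 methyl on the side of the C10 bridge), via C10 radical 23 (not isolated), via titanium enolate 24 (not isolated)
Conditions: Cp2TiCl2 (2.5 equiv), Mn dust, THF, rt (gives Cp2TiCl); added slowly to 22 (5 mM in THF), rt; then aq. NaH2PO4
Reagents that add atoms: none
Why: Cp2TiCl (trivalent titanium) gives one electron to the epoxide and the C10–O bond breaks because this yields the tertiary radical 23, while C9 keeps its oxygen and configuration as a titanium alkoxide; 23 adds to C4, the β-carbon of the C2 enone, and a second Cp2TiCl reduces the C3 α-keto radical to enolate 24, which makes the otherwise reversible closure irreversible. The closest known reaction type is the titanocene-mediated reductive epoxide opening with 4-exo radical cyclisation onto an α,β-unsaturated ketone, known for carvone-derived epoxy enones, which give pinane skeletons. The only ring closed is the cyclobutane C4–C5–C11–C10, in a 4-exo-trig mode (C3 stays outside the new ring). C10 is set by the frame, since the planar radical held in the seven-membered ring can reach C4 only with C9 turned away from the C1–C3 bridge and its methyl group over it; C4 is set by the cis ring fusion, since C10 hangs from C11 on one face of the cyclohexenone; C3 is set by protonation of 24 from the face of the C5 bridge and is erased later. The step needs cyclisation to outrun capture of 23 by titanium, which is secured because the bulky quaternary C6 takes the equatorial site on C5 and forces C10 into the axial site above C4, because tertiary radicals are trapped slowly by Cp2TiCl, and because slow addition keeps the titanium concentration low. Chemoselectivity rests on the inner-sphere opening of the epoxide being faster than reduction of the enone, and on the angelate β-carbon being reachable only through an eight-membered closure.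

Step 13
Reactants: 25 hydroxy ketone
Product: 26 9-O-trimethylsilyl ether of 25
Conditions: Me3SiOTf, 2,6-lutidine, CH2Cl2, −78 °C
Reagents that add atoms: trimethylsilyl triflate C[Si](C)(C)OS(=O)(=O)C(F)(F)F
Why: Silylation of the only hydroxyl masks C9–OH so that no alkoxide can form next to the C8 ester in step 14.

Step 14
Reactants: 26 silyl ether ketone
Product: 27 C1=C2 enol triflate of 26 (longipin-1-en-2-yl triflate)
Conditions: KN(SiMe3)2 (1.1 equiv), THF, −78 °C; Comins' reagent
Reagents that add atoms: Comins' reagent FC(F)(F)S(=O)(=O)N(c1ccc(Cl)cn1)S(=O)(=O)C(F)(F)F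
Why: Kinetic deprotonation takes the exposed C1 methylene (C3–H is tertiary and flanked by methyl and bridgehead, the ester α-protons are less acidic and more hindered) and O-sulfonylation gives the enol triflate, whose regiochemistry is not critical because either isomer would lead to the same allyl radical in step 16.

Step 15
Reactants: 27 enol triflate
Product: 29 9-hydroxylongipin-1-ene 7-angelate 8-[(R)-2-methylbutanoate], via silyl ether 28 (not isolated)
Conditions: Pd(OAc)2 (5 mol %), PPh3, HCO2H, Et3N, DMF, 60 °C; then aq. citric acid, MeOH, rt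
Reagents that add atoms: none
Why: Palladium-catalysed formate reduction of an enol triflate (oxidative addition of zerovalent palladium, decarboxylation of formate to a palladium hydride, reductive elimination) replaces OTf by H without touching the esters, and the labile Me3Si ether is solvolysed in the acidic work-up.

Step 16
Reactants: 29 alkene
Product: 30 target (4R,5S,7S,8S,9S,10R,11R)-7-angeloyloxy-9-hydroxy-8-[(2R)-2-methylbutanoyloxy]longipin-2-en-1-one
Conditions: Rh2(cap)4 (1 mol %), t-BuOOH (70% aq.), ClCH2CH2Cl, 40 °C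
Reagents that add atoms: tert-butyl hydroperoxide CC(C)(C)OO
Why: Allylic C–H oxidation with transposition: the bridgehead C11–H cannot give a conjugated radical, so hydrogen is taken from C3 (exposed on the face of the C5 bridge), the C1–C2–C3 allyl radical is the one that leads from α-pinene to verbenone, only its secondary C1 end can finish as a ketone, and the electron-poor angelate methyl groups and the hindered C9–OH are not attacked.

Compound list
1 | (1S,4R)-p-mentha-2,8-dien-1-ol | C[C@@]1(O)C=C[C@@H](CC1)C(C)=C | starting material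
2 | isobutyryl chloride | CC(C)C(=O)Cl | starting material
3 | (1S,4R)-1-methyl-4-(prop-1-en-2-yl)cyclohex-2-en-1-yl isobutyrate | CC(C)C(=O)O[C@]1(C)C=C[C@@H](CC1)C(C)=C | intermediate
4 | trimethylsilyl ketene acetal of 3 | CC(C)=C(O[Si](C)(C)C)O[C@]1(C)C=C[C@@H](CC1)C(C)=C | intermediate
5 | trimethylsilyl ester of 6 | C[Si](C)(C)OC(=O)C(C)(C)[C@H]1C=C(C)CC[C@H]1C(C)=C | intermediate
6 | 2-methyl-2-[(1S,6R)-3-methyl-6-(prop-1-en-2-yl)cyclohex-2-en-1-yl]propanoic acid | OC(=O)C(C)(C)[C@H]1C=C(C)CC[C@H]1C(C)=C | intermediate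
7 | 2-methyl-2-[(1S,6R)-3-methyl-6-(prop-1-en-2-yl)cyclohex-2-en-1-yl]propan-1-ol | OCC(C)(C)[C@H]1C=C(C)CC[C@H]1C(C)=C | intermediate
8 | 2-methyl-2-[(1S,6R)-3-methyl-6-(prop-1-en-2-yl)cyclohex-2-en-1-yl]propanal | O=CC(C)(C)[C@H]1C=C(C)CC[C@H]1C(C)=C | intermediate
9 | allyl methoxymethyl ether | C=CCOCOC | starting material
10 | (Z)-3-(methoxymethoxy)allyl-diisopinocampheylborane (Ipc from (−)-α-pinene) | COCO/C=C\CB([C@H]1C[C@H]2C[C@@H]([C@@H]1C)C2(C)C)[C@H]1C[C@H]2C[C@@H]([C@@H]1C)C2(C)C | intermediate
11 | diisopinocampheylborinate of 12 | B([C@H]1C[C@H]2C[C@@H]([C@@H]1C)C2(C)C)([C@H]1C[C@H]2C[C@@H]([C@@H]1C)C2(C)C)O[C@H]([C@@H](OCOC)C=C)C(C)(C)[C@H]1C=C(C)CC[C@H]1C(C)=C | intermediate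
12 | (3S,4S)-4-(methoxymethoxy)-2-methyl-2-[(1S,6R)-3-methyl-6-(prop-1-en-2-yl)cyclohex-2-en-1-yl]hex-5-en-3-ol | O[C@H]([C@@H](OCOC)C=C)C(C)(C)[C@H]1C=C(C)CC[C@H]1C(C)=C | intermediate
13 | angelic acid | C/C=C(/C)C(=O)O | starting material
14 | angelic 2,4,6-trichlorobenzoic anhydride | C/C=C(/C)C(=O)OC(=O)c1c(Cl)cc(Cl)cc1Cl | intermediate
15 | C7 angelate of 12 | C/C=C(/C)C(=O)O[C@H]([C@@H](OCOC)C=C)C(C)(C)[C@H]1C=C(C)CC[C@H]1C(C)=C | intermediate
16 | O-8 bromomethyl ether | C/C=C(/C)C(=O)O[C@H]([C@@H](OCBr)C=C)C(C)(C)[C@H]1C=C(C)CC[C@H]1C(C)=C | intermediate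
17 | C7 angelate with free C8–OH (open-chain triene) | C/C=C(/C)C(=O)O[C@H]([C@@H](O)C=C)C(C)(C)[C@H]1C=C(C)CC[C@H]1C(C)=C | intermediate
18 | himachala-3,9-dien-8-ol 7-angelate, cis-fused | C/C=C(/C)C(=O)O[C@@H]1[C@@H](O)C=C(C)[C@@H]2CCC(C)=C[C@@H]2C1(C)C | intermediate
19 | 9,10-epoxyhimachal-3-en-8-ol 7-angelate | C/C=C(/C)C(=O)O[C@@H]1[C@@H](O)[C@H]2O[C@@]2(C)[C@@H]3CCC(C)=C[C@@H]3C1(C)C | intermediate
20 | (R)-2-methylbutanoic acid | CC[C@@H](C)C(=O)O | starting material
21 | 9,10-epoxyhimachal-3-ene 7-angelate 8-[(R)-2-methylbutanoate] | C/C=C(/C)C(=O)O[C@@H]1[C@@H](OC(=O)[C@H](C)CC)[C@H]2O[C@@]2(C)[C@@H]3CCC(C)=C[C@@H]3C1(C)C | intermediate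
22 | 9,10-epoxyhimachal-3-en-2-one 7-angelate 8-[(R)-2-methylbutanoate] | C/C=C(/C)C(=O)O[C@@H]1[C@@H](OC(=O)[C@H](C)CC)[C@H]2O[C@@]2(C)[C@@H]3CC(=O)C(C)=C[C@@H]3C1(C)C | intermediate
23 | C10 tertiary radical, C9 titanium alkoxide | C/C=C(/C)C(=O)O[C@@H]1[C@@H](OC(=O)[C@H](C)CC)[C@@H](O[Ti](Cl)(C2C=CC=C2)C2C=CC=C2)[C](C)[C@@H]3CC(=O)C(C)=C[C@@H]3C1(C)C | intermediate
24 | tricyclic C2=C3 titanium enolate, C9 titanium alkoxide | C/C=C(/C)C(=O)O[C@@H]1[C@@H](OC(=O)[C@H](C)CC)[C@@H](O[Ti](Cl)(C4C=CC=C4)C4C=CC=C4)[C@@]2(C)[C@@H]3CC(O[Ti](Cl)(C4C=CC=C4)C4C=CC=C4)=C(C)[C@H]2[C@@H]3C1(C)C | intermediate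
25 | 9-hydroxylongipinan-2-one 7-angelate 8-[(R)-2-methylbutanoate] | C/C=C(/C)C(=O)O[C@@H]1[C@@H](OC(=O)[C@H](C)CC)[C@@H](O)[C@@]2(C)[C@@H]3CC(=O)[C@H](C)[C@H]2[C@@H]3C1(C)C | intermediate
26 | 9-O-trimethylsilyl ether of 25 | C/C=C(/C)C(=O)O[C@@H]1[C@@H](OC(=O)[C@H](C)CC)[C@@H](O[Si](C)(C)C)[C@@]2(C)[C@@H]3CC(=O)[C@H](C)[C@H]2[C@@H]3C1(C)C | intermediate
27 | C1=C2 enol triflate of 26 | C/C=C(/C)C(=O)O[C@@H]1[C@@H](OC(=O)[C@H](C)CC)[C@@H](O[Si](C)(C)C)[C@@]2(C)[C@@H]3C=C(OS(=O)(=O)C(F)(F)F)[C@H](C)[C@H]2[C@@H]3C1(C)C | intermediate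
28 | 9-O-trimethylsilyl ether of 29 | C/C=C(/C)C(=O)O[C@@H]1[C@@H](OC(=O)[C@H](C)CC)[C@@H](O[Si](C)(C)C)[C@@]2(C)[C@@H]3C=C[C@H](C)[C@H]2[C@@H]3C1(C)C | intermediate
29 | 9-hydroxylongipin-1-ene 7-angelate 8-[(R)-2-methylbutanoate] | C/C=C(/C)C(=O)O[C@@H]1[C@@H](OC(=O)[C@H](C)CC)[C@@H](O)[C@@]2(C)[C@@H]3C=C[C@H](C)[C@H]2[C@@H]3C1(C)C | intermediate
30 | (4R,5S,7S,8S,9S,10R,11R)-7-angeloyloxy-9-hydroxy-8-[(2R)-2-methylbutanoyloxy]longipin-2-en-1-one | C/C=C(/C)C(=O)O[C@@H]1[C@@H](OC(=O)[C@H](C)CC)[C@@H](O)[C@@]2(C)[C@@H]3C(=O)C=C(C)[C@H]2[C@@H]3C1(C)C | target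

Total step count: 16. Longest linear sequence: 16 steps (1 to 30).

Steps most likely to fail

Step 12. The tertiary C10 radical may be intercepted by a second Cp2TiCl before the slow 4-exo closure. This would happen by loss of a methyl hydrogen to give an exocyclic allylic alcohol, or by deoxygenation back to the alkene. The fallback sets out from 22 and comes back at 25. It makes the same radical by halogen abstraction in a chain process that holds no metal radical trap. MgBr2·OEt2 in Et2O at −20 °C should open the epoxide of 22 at the tertiary carbon with inversion to the C10-bromo C9-alcohol, bromohydrin F1. Slow addition of (Me3Si)3SiH and Et3B/air to a dilute toluene solution of F1 should release the C10 radical. Its only competitor is then a dilute, slow hydrogen donor, and hydrogen transfer to the cyclised C3 radical gives 25.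

Step 16. Abstraction of the hindered C3–H may be slow, and the allyl radical may be captured at its tertiary C3 end, which leads to a dead-end peroxide instead of the ketone. The fallback sets out from 26 and comes back at 30. It brings oxygen to C1 by enolate chemistry and then removes the C2 oxygen.
- KN(SiMe3)2 followed by 2-(phenylsulfonyl)-3-phenyloxaziridine should hydroxylate C1 from the face of the C5 bridge to give α-hydroxy ketone F2.
- Dess–Martin periodinane should give the 1,2-dione, which can enolise only toward C3 because C11 is a bridgehead, and it is therefore obtained as diosphenol F3.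
- PhNTf2 and Et3N should give enol triflate F4.
- Pd(OAc)2, PPh3, HCO2H and Et3N should replace OTf by H to give the silyl ether of the target F5.
- Aqueous citric acid in MeOH then frees 30.

Step 5. Addition of the bulky borane to the neopentyl aldehyde may be slow. Warming may then erode the Z geometry of the reagent and with it the syn selectivity. The fallback sets out from 8 and comes back at 12. It builds C7–C8 by an auxiliary-controlled boron aldol reaction instead of an allylation.
- (R)-4-Benzyloxazolidin-2-one is N-acylated with (methoxymethoxy)acetyl chloride (n-BuLi, THF) to the glycolyl imide F6.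
- The Bu2BOTf/Et3N enolate of F6 should add to 8 through the Evans syn transition state to give the syn-aldol adduct F7.
- Me(MeO)NH·HCl and AlMe3 should give Weinreb amide F8.
- i-Bu2AlH at −78 °C should give aldehyde F9.
- Wittig methylenation with Ph3P=CH2 returns 12.

Further compounds
F1 | step 12 | C10-bromo C9-hydroxy himachal-3-en-2-one diester (bromohydrin) | C/C=C(/C)C(=O)O[C@@H]1[C@@H](OC(=O)[C@H](C)CC)[C@@H](O)[C@](C)(Br)[C@@H]2CC(=O)C(C)=C[C@@H]2C1(C)C
F2 | step 16 | 1-hydroxy derivative of 26 (α-hydroxy ketone) | C/C=C(/C)C(=O)O[C@@H]1[C@@H](OC(=O)[C@H](C)CC)[C@@H](O[Si](C)(C)C)[C@@]2(C)[C@@H]3[C@@H](O)C(=O)[C@H](C)[C@H]2[C@@H]3C1(C)C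
F3 | step 16 | 2-hydroxylongipin-2-en-1-one 9-silyl ether (diosphenol) | C/C=C(/C)C(=O)O[C@@H]1[C@@H](OC(=O)[C@H](C)CC)[C@@H](O[Si](C)(C)C)[C@@]2(C)[C@@H]3C(=O)C(O)=C(C)[C@H]2[C@@H]3C1(C)C
F4 | step 16 | 2-triflyloxylongipin-2-en-1-one 9-silyl ether (enol triflate) | C/C=C(/C)C(=O)O[C@@H]1[C@@H](OC(=O)[C@H](C)CC)[C@@H](O[Si](C)(C)C)[C@@]2(C)[C@@H]3C(=O)C(OS(=O)(=O)C(F)(F)F)=C(C)[C@H]2[C@@H]3C1(C)C
F5 | step 16 | 9-O-trimethylsilyl ether of the target | C/C=C(/C)C(=O)O[C@@H]1[C@@H](OC(=O)[C@H](C)CC)[C@@H](O[Si](C)(C)C)[C@@]2(C)[C@@H]3C(=O)C=C(C)[C@H]2[C@@H]3C1(C)C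
F6 | step 5 | (R)-4-benzyl-3-[(methoxymethoxy)acetyl]oxazolidin-2-one | COCOCC(=O)N1[C@H](Cc2ccccc2)COC1=O
F7 | step 5 | syn-aldol adduct of F6 and 8 | O=C1OC[C@@H](Cc2ccccc2)N1C(=O)[C@H](OCOC)[C@@H](O)C(C)(C)[C@H]1C=C(C)CC[C@H]1C(C)=C
F8 | step 5 | Weinreb amide from F7 | CON(C)C(=O)[C@H](OCOC)[C@@H](O)C(C)(C)[C@H]1C=C(C)CC[C@H]1C(C)=C
F9 | step 5 | 3-hydroxy-2-(methoxymethoxy) aldehyde from F8 | O=C[C@H](OCOC)[C@@H](O)C(C)(C)[C@H]1C=C(C)CC[C@H]1C(C)=C
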